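The route rests on cutting the ether bond C1–O2 of the oxepane ring (O2–C3–C4–C5–C6–C7–C1; C1 is the quaternary carbon carrying lactone carbonyl C9, C7 the ring carbinol), with C9 masked as a vinyl group. The feature exploited is that C1–O2 and C7–OH are vicinal and anti, the imprint of an epoxide opened with inversion at C1. In one operation the C3 hydroxyl opens a C1/C7 vinyl epoxide at its tertiary allylic carbon, closing the seven-membered ring and setting C1 while C7 keeps the epoxide oxygen. The precursor is an acyclic vinyl epoxide with free C3–OH, a C4 triethylsilyl ether and both side-chain stubs as protected primary alcohols.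

Key step: step 18

Labels: C1 (bears chain A and C9), O2 (ring ether), C3 (bears chain B), C4 (bears CH3 and lactone oxygen O8), C5, C6, C7 (CHOH), C9 (C=O). Chain A is (Z)-CH2CH2CH=C(CH3)CH2OH on C1 and chain B is (Z)-CH2CH2C(CH3)=CHCH2OH on C3. The target is C1 R, C3 S, C4 R, C7 S.

Assumption: the usual facial rules hold (the D-fructose-derived Shi ketone gives R,R-epoxides from E-trisubstituted alkenes; L-(+)-tartrate gives 2S-epoxy alcohols), so the L-fructose-derived ketone and D-(−)-diethyl tartrate, both purchased, are used here.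

Step 1
Reactants: 1 propane-1,3-diol
Product: 2 3-[(4-methoxyphenyl)methoxy]propan-1-ol
Conditions: 1 (3 equiv), NaH (1 equiv), THF/DMF, 0 °C; PMBCl (1 equiv), Bu4NI (cat.), rt
Reagents that add atoms: 4-methoxybenzyl chloride, COc1ccc(CCl)cc1
Why: Williamson etherification of the monoalkoxide of the symmetric diol (used in excess) gives the mono-PMB ether; PMB is put on the chain B oxygen because it can later be removed oxidatively under neutral conditions beside silyl ethers, an alkene and the lactone.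

Step 2
Reactants: 2 3-[(4-methoxyphenyl)methoxy]propan-1-ol
Product: 3 3-[(4-methoxyphenyl)methoxy]propanal
Conditions: TEMPO (cat.), PhI(OAc)2, CH2Cl2, rt
Reagents that add atoms: none
Why: TEMPO/PhI(OAc)2 oxidation of a primary alcohol stops at the aldehyde under non-basic conditions, which avoids β-elimination of the β-alkoxy aldehyde.

Step 3
Reactants: 3 3-[(4-methoxyphenyl)methoxy]propanal; 4 isopropenylmagnesium bromide
Product: 5 rac-5-[(4-methoxyphenyl)methoxy]-2-methylpent-1-en-3-ol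
Conditions: THF, −78 → 0 °C; aq. NH4Cl
Reagents that add atoms: none
Why: Grignard 1,2-addition gives the 2-methylallyl carbinol needed for the Claisen step; its stereocentre is left racemic because step 4 destroys it.

Step 4
Reactants: 5 rac-5-[(4-methoxyphenyl)methoxy]-2-methylpent-1-en-3-ol; 6 triethyl orthoacetate
Product: 8 ethyl (4E)-7-[(4-methoxyphenyl)methoxy]-4-methylhept-4-enoate, via mixed ketene acetal 7 (not isolated)
Conditions: 6 (6 equiv), EtCO2H (cat.), 140 °C, EtOH distilled off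
Reagents that add atoms: none
Why: Johnson–Claisen [3,3]-sigmatropic rearrangement through a chair transition state with the side chain equatorial should give the trisubstituted (E)-alkene (C3=C4) and the two-carbon ester arm C6–C7.

Step 5
Reactants: 8 ethyl (4E)-7-[(4-methoxyphenyl)methoxy]-4-methylhept-4-enoate
Product: 9 ethyl 3-[(2S,3S)-3-{2-[(4-methoxyphenyl)methoxy]ethyl}-2-methyloxiran-2-yl]propanoate
Conditions: L-fructose-derived Shi ketone (1,2:4,5-di-O-isopropylidene-β-L-erythro-2,3-hexodiulo-2,6-pyranose, 0.3 equiv), KHSO5 (as 2KHSO5·KHSO4·K2SO4), K2CO3, Bu4NHSO4 (cat.), MeCN/CH2(OMe)2, aq. Na2B4O7 buffer (pH 10.5), 0 °C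
Reagents that add atoms: potassium peroxymonosulfate, [K+].OOS(=O)(=O)[O-]
Why: Shi asymmetric epoxidation (chiral dioxirane, spiro transition state) of the electron-rich (E)-trisubstituted alkene; the L-fructose-derived ketone is expected to give the (S,S)-epoxide, which fixes C3 and prepares C4 for inversion.

Step 6
Reactants: 9 ethyl 3-[(2S,3S)-3-{2-[(4-methoxyphenyl)methoxy]ethyl}-2-methyloxiran-2-yl]propanoate
Product: 11 (5R)-5-{(1S)-1-hydroxy-3-[(4-methoxyphenyl)methoxy]propyl}-5-methyloxolan-2-one, via epoxy acid 10 (not isolated)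
Conditions: LiOH, THF/H2O, 0 °C → rt; then 1 M HCl to pH 3, rt
Reagents that add atoms: lithium hydroxide, [Li+].[OH-]
Why: Saponification, then acid-triggered 5-exo opening of the epoxide by the carboxyl group at the tertiary C4 with inversion, gives the γ-lactone and so the anti C3 (S)/C4 (R) dioxygen pattern.

Step 7
Reactants: 11 (5R)-5-{(1S)-1-hydroxy-3-[(4-methoxyphenyl)methoxy]propyl}-5-methyloxolan-2-one
Product: 12 (4R,5S)-7-[(4-methoxyphenyl)methoxy]-4-methylheptane-1,4,5-triol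
Conditions: LiAlH4, THF, 0 °C; then H2O, aq. NaOH
Reagents that add atoms: none
Why: Hydride reduction of the lactone opens it to the C7 primary alcohol and the tertiary C4–OH without touching the PMB ether.

Step 8
Reactants: 12 (4R,5S)-7-[(4-methoxyphenyl)methoxy]-4-methylheptane-1,4,5-triol
Product: 13 1-methoxy-4-({[(3S,4R)-4-methyl-3,4,7-tris(triethylsilyloxy)heptyl]oxy}methyl)benzene
Conditions: Et3SiOTf (3.5 equiv), 2,6-lutidine, CH2Cl2, −78 → 0 °C
Reagents that add atoms: triethylsilyl trifluoromethanesulfonate, CC[Si](CC)(CC)OS(=O)(=O)C(F)(F)F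
Why: Silyl triflate silylation covers all three hydroxyls, including the hindered tertiary C4–OH whose triethylsilyl ether must block that oxygen in the key step.

Step 9
Reactants: 13 1-methoxy-4-({[(3S,4R)-4-methyl-3,4,7-tris(triethylsilyloxy)heptyl]oxy}methyl)benzene
Product: 14 (4R,5S)-7-[(4-methoxyphenyl)methoxy]-4-methyl-4,5-bis(triethylsilyloxy)heptanal
Conditions: (COCl)2, DMSO, CH2Cl2, −78 → −30 °C; then Et3N, −78 °C → rt
Reagents that add atoms: none
Why: Under Swern conditions a primary triethylsilyl ether is cleaved and oxidised directly to the aldehyde while secondary and tertiary triethylsilyl ethers persist, so the open-chain C7 aldehyde is obtained without a free C4–OH and hence without lactol formation.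

Step 10
Reactants: 15 3-bromopropan-1-ol
Product: 16 (3-bromopropoxy)(tert-butyl)diphenylsilane
Conditions: t-BuPh2SiCl, imidazole, CH2Cl2, 0 °C → rt
Reagents that add atoms: tert-butyl(chloro)diphenylsilane, CC(C)(C)[Si](Cl)(c1ccccc1)c1ccccc1
Why: Standard silylation; the bulky and weakly Lewis-basic TBDPS ether is chosen for the chain A oxygen so that it cannot add 5-exo to C1 in the key step.

Step 11
Reactants: 17 ethyl 2-(diphenoxyphosphoryl)acetate; 16 (3-bromopropoxy)(tert-butyl)diphenylsilane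
Product: 18 rac-ethyl 5-[(tert-butyldiphenylsilyl)oxy]-2-(diphenoxyphosphoryl)pentanoate
Conditions: NaH, DMF, 0 °C; then 16, NaI (cat.), 50 °C
Reagents that add atoms: none
Why: C-alkylation of the sodium salt of the phosphonoacetate by the primary halide (iodide formed in situ) puts the chain A stub on the olefination reagent.

Step 12
Reactants: 14 (4R,5S)-7-[(4-methoxyphenyl)methoxy]-4-methyl-4,5-bis(triethylsilyloxy)heptanal; 18 rac-ethyl 5-[(tert-butyldiphenylsilyl)oxy]-2-(diphenoxyphosphoryl)pentanoate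
Product: 19 ethyl (2Z,6R,7S)-2-{3-[(tert-butyldiphenylsilyl)oxy]propyl}-9-[(4-methoxyphenyl)methoxy]-6-methyl-6,7-bis(triethylsilyloxy)non-2-enoate
Conditions: 18, NaH, THF, 0 °C; then 14, −78 → −20 °C
Reagents that add atoms: none
Why: Z-selective Horner–Wadsworth–Emmons olefination (diaryl phosphonate, Ando variant; fast irreversible elimination from the kinetic adduct) should place the ester carbon (future C9) cis to C6 on the new C1=C7 bond.

Step 13
Reactants: 19 ethyl (2Z,6R,7S)-2-{3-[(tert-butyldiphenylsilyl)oxy]propyl}-9-[(4-methoxyphenyl)methoxy]-6-methyl-6,7-bis(triethylsilyloxy)non-2-enoate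
Product: 20 (2Z,6R,7S)-2-{3-[(tert-butyldiphenylsilyl)oxy]propyl}-9-[(4-methoxyphenyl)methoxy]-6-methyl-6,7-bis(triethylsilyloxy)non-2-en-1-ol
Conditions: i-Bu2AlH (2.5 equiv), CH2Cl2, −78 °C; aq. KNaC4H4O6
Reagents that add atoms: none
Why: 1,2-Reduction of the α,β-unsaturated ester gives the (Z)-allylic alcohol with the olefin geometry unchanged.

Step 14
Reactants: 20 (2Z,6R,7S)-2-{3-[(tert-butyldiphenylsilyl)oxy]propyl}-9-[(4-methoxyphenyl)methoxy]-6-methyl-6,7-bis(triethylsilyloxy)non-2-en-1-ol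
Product: 21 [(2R,3S)-2-{3-[(tert-butyldiphenylsilyl)oxy]propyl}-3-{(3R,4S)-6-[(4-methoxyphenyl)methoxy]-3-methyl-3,4-bis(triethylsilyloxy)hexyl}oxiran-2-yl]methanol
Conditions: Ti(OiPr)4 (0.3 equiv), D-(−)-diethyl tartrate (0.36 equiv), t-BuOOH (2 equiv), 4 Å MS, CH2Cl2, −20 °C
Reagents that add atoms: tert-butyl hydroperoxide, CC(C)(C)OO
Why: Sharpless asymmetric epoxidation under reagent control; with D-(−)-tartrate the (Z)-allylic alcohol should give the (2R,3S)-epoxy alcohol, which sets C7 (S) and the C1 configuration that step 18 inverts.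

Step 15
Reactants: 21 [(2R,3S)-2-{3-[(tert-butyldiphenylsilyl)oxy]propyl}-3-{(3R,4S)-6-[(4-methoxyphenyl)methoxy]-3-methyl-3,4-bis(triethylsilyloxy)hexyl}oxiran-2-yl]methanol
Product: 22 (2S,3S)-2-{3-[(tert-butyldiphenylsilyl)oxy]propyl}-3-{(3R,4S)-6-[(4-methoxyphenyl)methoxy]-3-methyl-3,4-bis(triethylsilyloxy)hexyl}oxirane-2-carbaldehyde
Conditions: Dess–Martin periodinane, NaHCO3, CH2Cl2, 0 °C → rt
Reagents that add atoms: none
Why: Buffered Dess–Martin oxidation gives the epoxy aldehyde, whose α-carbon is quaternary and cannot epimerise.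

Step 16
Reactants: 22 (2S,3S)-2-{3-[(tert-butyldiphenylsilyl)oxy]propyl}-3-{(3R,4S)-6-[(4-methoxyphenyl)methoxy]-3-methyl-3,4-bis(triethylsilyloxy)hexyl}oxirane-2-carbaldehyde
Product: 23 tert-butyl(3-{(2R,3S)-2-ethenyl-3-[(3R,4S)-6-[(4-methoxyphenyl)methoxy]-3-methyl-3,4-bis(triethylsilyloxy)hexyl]oxiran-2-yl}propoxy)diphenylsilane
Conditions: Ph3PCH3Br, KN(SiMe3)2, THF, 0 °C; then 22, −78 → 0 °C
Reagents that add atoms: methyltriphenylphosphonium bromide, C[P+](c1ccccc1)(c1ccccc1)c1ccccc1.[Br-]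
Why: Wittig methylenation turns the aldehyde into the vinyl group that masks C9 and activates C1.

Step 17
Reactants: 23 tert-butyl(3-{(2R,3S)-2-ethenyl-3-[(3R,4S)-6-[(4-methoxyphenyl)methoxy]-3-methyl-3,4-bis(triethylsilyloxy)hexyl]oxiran-2-yl}propoxy)diphenylsilane
Product: 24 (3S,4R)-6-[(2S,3R)-3-{3-[(tert-butyldiphenylsilyl)oxy]propyl}-3-ethenyloxiran-2-yl]-1-[(4-methoxyphenyl)methoxy]-4-methyl-4-(triethylsilyloxy)hexan-3-ol
Conditions: HF·pyridine, pyridine, THF, 0 °C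
Reagents that add atoms: none
Why: Buffered HF·pyridine should cleave the secondary triethylsilyl ether faster than the more hindered tertiary one and leave the TBDPS and PMB ethers and the epoxide alone, so that only the C3 hydroxyl is freed.

Step 18
Reactants: 24 (3S,4R)-6-[(2S,3R)-3-{3-[(tert-butyldiphenylsilyl)oxy]propyl}-3-ethenyloxiran-2-yl]-1-[(4-methoxyphenyl)methoxy]-4-methyl-4-(triethylsilyloxy)hexan-3-ol
Product: 25 (2S,3S,6R,7S)-2-{3-[(tert-butyldiphenylsilyl)oxy]propyl}-2-ethenyl-7-{2-[(4-methoxyphenyl)methoxy]ethyl}-6-methyl-6-(triethylsilyloxy)oxepan-3-ol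
Conditions: CSA (0.1 equiv), CH2Cl2 (0.005 M), −40 → 0 °C
Reagents that add atoms: none
Why: CSA protonates the epoxide oxygen, and the C1–O bond, weakened because C1 is both tertiary and allylic, is attacked from the rear by the C3 hydroxyl (borderline SN2 with inversion at C1); this is the known acid-catalysed endo-selective cyclisation of hydroxy vinyl epoxides to tetrahydropyrans and oxepanes. The oxepane (O2–C3–C4–C5–C6–C7–C1) closes in the 7-endo-tet mode, the 6-exo alternative at the unactivated secondary C7 lacking any such stabilisation. The one new stereocentre, C1, follows from inversion of the epoxide (C1 R, C7 S) set in step 14, and C7 keeps the epoxide oxygen with its configuration, which gives the anti C1–O2/C7–OH relationship. The step needs the C3–OH to be the only nucleophile: the triethylsilyl ether blocks the tertiary C4 oxygen (which would otherwise close a six-membered ring at C1 or a five-membered ring at C7), the bulky TBDPS ether keeps the chain A oxygen from adding to C1, and the PMB ether is too remote to reach the epoxide. Catalytic acid, high dilution, low temperature and a non-nucleophilic solvent are meant to hold back elimination or 1,2-shift at the ionisable tertiary allylic centre.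

Step 19
Reactants: 25 (2S,3S,6R,7S)-2-{3-[(tert-butyldiphenylsilyl)oxy]propyl}-2-ethenyl-7-{2-[(4-methoxyphenyl)methoxy]ethyl}-6-methyl-6-(triethylsilyloxy)oxepan-3-ol
Product: 26 (2S,3S,6R,7S)-3-[(tert-butyldimethylsilyl)oxy]-2-{3-[(tert-butyldiphenylsilyl)oxy]propyl}-2-ethenyl-7-{2-[(4-methoxyphenyl)methoxy]ethyl}-6-methyl-6-(triethylsilyloxy)oxepane
Conditions: t-BuMe2SiOTf, 2,6-lutidine, CH2Cl2, −78 → 0 °C
Reagents that add atoms: tert-butyldimethylsilyl trifluoromethanesulfonate, CC(C)(C)[Si](C)(C)OS(=O)(=O)C(F)(F)F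
Why: Silyl triflate silylation of the hindered C7 carbinol protects it from oxidation and keeps it from acting as a nucleophile or proton source in the later iodination, Wittig and organozinc steps.

Step 20
Reactants: 26 (2S,3S,6R,7S)-3-[(tert-butyldimethylsilyl)oxy]-2-{3-[(tert-butyldiphenylsilyl)oxy]propyl}-2-ethenyl-7-{2-[(4-methoxyphenyl)methoxy]ethyl}-6-methyl-6-(triethylsilyloxy)oxepane
Product: 27 (2S,3R,6S,7S)-6-[(tert-butyldimethylsilyl)oxy]-7-ethenyl-7-(3-hydroxypropyl)-2-{2-[(4-methoxyphenyl)methoxy]ethyl}-3-methyloxepan-3-ol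
Conditions: Bu4NF (3 equiv), THF, 0 °C → rt
Reagents that add atoms: none
Why: Fluoride removes the tertiary triethylsilyl ether (its task is done) and the primary TBDPS ether, while the hindered secondary TBS ether next to the quaternary C1 is expected to react most slowly and survive.

Step 21
Reactants: 27 (2S,3R,6S,7S)-6-[(tert-butyldimethylsilyl)oxy]-7-ethenyl-7-(3-hydroxypropyl)-2-{2-[(4-methoxyphenyl)methoxy]ethyl}-3-methyloxepan-3-ol
Product: 28 (2S,3R,6S,7S)-6-[(tert-butyldimethylsilyl)oxy]-7-ethenyl-7-(3-iodopropyl)-2-{2-[(4-methoxyphenyl)methoxy]ethyl}-3-methyloxepan-3-ol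
Conditions: I2, PPh3, imidazole, CH2Cl2, 0 °C
Reagents that add atoms: iodine, II
Why: Appel-type iodination converts only the primary alcohol (the C4–OH is tertiary), which removes the chain A hydroxyl before C9 is unmasked so that it can never form a spiro lactol or a translactonised spiro lactone.

Step 22
Reactants: 28 (2S,3R,6S,7S)-6-[(tert-butyldimethylsilyl)oxy]-7-ethenyl-7-(3-iodopropyl)-2-{2-[(4-methoxyphenyl)methoxy]ethyl}-3-methyloxepan-3-ol
Product: 31 (1R,2S,5R,9S)-2-[(tert-butyldimethylsilyl)oxy]-1-(3-iodopropyl)-9-{2-[(4-methoxyphenyl)methoxy]ethyl}-5-methyl-6,8-dioxabicyclo[3.2.2]nonan-7-ol, via vicinal diol 29 (not isolated), via hydroxy aldehyde 30 (not isolated)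
Conditions: K2OsO4·2H2O (2 mol %), NaIO4 (4 equiv), 2,6-lutidine, 1,4-dioxane/H2O (3:1), rt
Reagents that add atoms: sodium periodate, [Na+].[O-]I(=O)(=O)=O
Why: Lemieux–Johnson cleavage (osmate-catalysed dihydroxylation, then periodate cleavage) turns the vinyl group into the C9 aldehyde, which the cis tertiary C4–OH should capture as the bridged six-membered lactol; osmate/periodate is used instead of ozone to spare the PMB ether.

Step 23
Reactants: 31 (1R,2S,5R,9S)-2-[(tert-butyldimethylsilyl)oxy]-1-(3-iodopropyl)-9-{2-[(4-methoxyphenyl)methoxy]ethyl}-5-methyl-6,8-dioxabicyclo[3.2.2]nonan-7-ol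
Product: 32 (1R,2S,5R,9S)-2-[(tert-butyldimethylsilyl)oxy]-1-(3-iodopropyl)-9-{2-[(4-methoxyphenyl)methoxy]ethyl}-5-methyl-6,8-dioxabicyclo[3.2.2]nonan-7-one
Conditions: nPr4N[RuO4] (5 mol %), N-methylmorpholine N-oxide, 4 Å MS, CH2Cl2, rt
Reagents that add atoms: none
Why: Ley–Griffith oxidation of the lactol gives the bridged lactone C9(=O)–O8–C4; no other oxidisable hydroxyl is present.

Step 24
Reactants: 32 (1R,2S,5R,9S)-2-[(tert-butyldimethylsilyl)oxy]-1-(3-iodopropyl)-9-{2-[(4-methoxyphenyl)methoxy]ethyl}-5-methyl-6,8-dioxabicyclo[3.2.2]nonan-7-one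
Product: 33 {3-[(1R,2S,5R,9S)-2-[(tert-butyldimethylsilyl)oxy]-9-{2-[(4-methoxyphenyl)methoxy]ethyl}-5-methyl-7-oxo-6,8-dioxabicyclo[3.2.2]nonan-1-yl]propyl}triphenylphosphonium iodide
Conditions: PPh3 (3 equiv), MeCN, 80 °C
Reagents that add atoms: triphenylphosphine, c1ccc(cc1)P(c1ccccc1)c1ccccc1
Why: SN2 quaternisation of triphenylphosphine by the unhindered primary iodide gives the phosphonium salt.

Step 25
Reactants: 33 {3-[(1R,2S,5R,9S)-2-[(tert-butyldimethylsilyl)oxy]-9-{2-[(4-methoxyphenyl)methoxy]ethyl}-5-methyl-7-oxo-6,8-dioxabicyclo[3.2.2]nonan-1-yl]propyl}triphenylphosphonium iodide; 34 1-[(tert-butyldimethylsilyl)oxy]propan-2-one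
Product: 36 (1R,2S,5R,9S)-2-[(tert-butyldimethylsilyl)oxy]-1-{(3Z)-5-[(tert-butyldimethylsilyl)oxy]-4-methylpent-3-en-1-yl}-9-{2-[(4-methoxyphenyl)methoxy]ethyl}-5-methyl-6,8-dioxabicyclo[3.2.2]nonan-7-one, via phosphorus ylide 35 (not isolated)
Conditions: NaN(SiMe3)2 (1.0 equiv), THF, −78 °C; then 34 (3 equiv), −78 °C → rt
Reagents that add atoms: none
Why: Wittig olefination of a non-stabilised ylide with an α-silyloxy methyl ketone is a known Z-selective route to trisubstituted allylic ethers, so chain A arrives in the alcohol oxidation state and no ester has to be reduced beside the lactone; the lactone has no α-hydrogen, and the ylide is trapped at −78 °C by excess ketone.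

Step 26
Reactants: 36 (1R,2S,5R,9S)-2-[(tert-butyldimethylsilyl)oxy]-1-{(3Z)-5-[(tert-butyldimethylsilyl)oxy]-4-methylpent-3-en-1-yl}-9-{2-[(4-methoxyphenyl)methoxy]ethyl}-5-methyl-6,8-dioxabicyclo[3.2.2]nonan-7-one
Product: 37 (1R,2S,5R,9S)-2-[(tert-butyldimethylsilyl)oxy]-1-{(3Z)-5-[(tert-butyldimethylsilyl)oxy]-4-methylpent-3-en-1-yl}-9-(2-hydroxyethyl)-5-methyl-6,8-dioxabicyclo[3.2.2]nonan-7-one
Conditions: DDQ, CH2Cl2/aq. phosphate buffer (pH 7), 0 °C
Reagents that add atoms: none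
Why: DDQ oxidation of the electron-rich PMB ether and hydrolysis of the resulting oxocarbenium ion free the chain B alcohol under neutral conditions that silyl ethers, the trisubstituted alkene and the lactone tolerate.

Step 27
Reactants: 37 (1R,2S,5R,9S)-2-[(tert-butyldimethylsilyl)oxy]-1-{(3Z)-5-[(tert-butyldimethylsilyl)oxy]-4-methylpent-3-en-1-yl}-9-(2-hydroxyethyl)-5-methyl-6,8-dioxabicyclo[3.2.2]nonan-7-one
Product: 38 (1R,2S,5R,9S)-2-[(tert-butyldimethylsilyl)oxy]-1-{(3Z)-5-[(tert-butyldimethylsilyl)oxy]-4-methylpent-3-en-1-yl}-9-(2-iodoethyl)-5-methyl-6,8-dioxabicyclo[3.2.2]nonan-7-one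
Conditions: I2, PPh3, imidazole, CH2Cl2, 0 °C
Reagents that add atoms: iodine, II
Why: Appel-type iodination of the only free (primary) alcohol gives the electrophile for zinc insertion.

Step 28
Reactants: 39 but-2-yn-1-ol
Product: 41 (2Z)-3-iodobut-2-en-1-ol, via cyclic alkenylaluminate 40 (not isolated)
Conditions: NaAlH2(OCH2CH2OCH3)2, Et2O, 0 °C → rt; then I2, THF, −78 → 0 °C
Reagents that add atoms: iodine, II
Why: Hydroxyl-directed trans-hydroalumination of the propargylic alcohol places aluminium on C3 in a five-membered chelate, and iodinolysis with retention gives the alkenyl iodide with iodine cis to CH2OH.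

Step 29
Reactants: 41 (2Z)-3-iodobut-2-en-1-ol
Product: 42 tert-butyl{[(2Z)-3-iodobut-2-en-1-yl]oxy}dimethylsilane
Conditions: t-BuMe2SiCl, imidazole, CH2Cl2, rt
Reagents that add atoms: tert-butyl(chloro)dimethylsilane, CC(C)(C)[Si](C)(C)Cl
Why: Silylation of the primary alcohol removes the acidic proton that would quench the organozinc reagent of step 30.

Step 30
Reactants: 38 (1R,2S,5R,9S)-2-[(tert-butyldimethylsilyl)oxy]-1-{(3Z)-5-[(tert-butyldimethylsilyl)oxy]-4-methylpent-3-en-1-yl}-9-(2-iodoethyl)-5-methyl-6,8-dioxabicyclo[3.2.2]nonan-7-one; 42 tert-butyl{[(2Z)-3-iodobut-2-en-1-yl]oxy}dimethylsilane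
Product: 44 (1R,2S,5R,9S)-2-[(tert-butyldimethylsilyl)oxy]-9-{(3Z)-5-[(tert-butyldimethylsilyl)oxy]-3-methylpent-3-en-1-yl}-1-{(3Z)-5-[(tert-butyldimethylsilyl)oxy]-4-methylpent-3-en-1-yl}-5-methyl-6,8-dioxabicyclo[3.2.2]nonan-7-one, via alkylzinc iodide 43 (not isolated)
Conditions: Zn dust (activated: BrCH2CH2Br, Me3SiCl), DMA, 40 °C; then 42, Pd(PPh3)4 (5 mol %), THF, 40 °C
Reagents that add atoms: none
Why: Negishi sp3–sp2 coupling; zinc insertion into the primary iodide tolerates the lactone and silyl ethers (the ring oxygen is γ to zinc, so no β-elimination), and palladium-catalysed coupling with the (Z)-alkenyl iodide proceeds with retention of olefin geometry to complete chain B.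

Step 31
Reactants: 44 (1R,2S,5R,9S)-2-[(tert-butyldimethylsilyl)oxy]-9-{(3Z)-5-[(tert-butyldimethylsilyl)oxy]-3-methylpent-3-en-1-yl}-1-{(3Z)-5-[(tert-butyldimethylsilyl)oxy]-4-methylpent-3-en-1-yl}-5-methyl-6,8-dioxabicyclo[3.2.2]nonan-7-one
Product: 45 (1R,2S,5R,9S)-2-hydroxy-9-[(3Z)-5-hydroxy-3-methylpent-3-en-1-yl]-1-[(3Z)-5-hydroxy-4-methylpent-3-en-1-yl]-5-methyl-6,8-dioxabicyclo[3.2.2]nonan-7-one (CNP0105745.1)
Conditions: HF·pyridine, pyridine, THF, 0 °C → rt
Reagents that add atoms: none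
Why: Buffered fluoride cleaves the two primary allylic and the one secondary TBS ether without opening the hindered lactone or ionising the allylic alcohols, which should give the target.

Compound list
1 | propane-1,3-diol | OCCCO | starting material
2 | 3-[(4-methoxyphenyl)methoxy]propan-1-ol | COc1ccc(COCCCO)cc1 | intermediate
3 | 3-[(4-methoxyphenyl)methoxy]propanal | COc1ccc(COCCC=O)cc1 | intermediate
4 | isopropenylmagnesium bromide | CC(=C)[Mg]Br | starting material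
5 | rac-5-[(4-methoxyphenyl)methoxy]-2-methylpent-1-en-3-ol | C=C(C)C(O)CCOCc1ccc(OC)cc1 | intermediate
6 | triethyl orthoacetate | CCOC(C)(OCC)OCC | starting material
7 | rac-1-({[3-(1-ethoxyethenyloxy)-4-methylpent-4-en-1-yl]oxy}methyl)-4-methoxybenzene (mixed ketene acetal) | C=C(OCC)OC(CCOCc1ccc(OC)cc1)C(C)=C | intermediate (not isolated)
8 | ethyl (4E)-7-[(4-methoxyphenyl)methoxy]-4-methylhept-4-enoate | CCOC(=O)CC/C(C)=C/CCOCc1ccc(OC)cc1 | intermediate
9 | ethyl 3-[(2S,3S)-3-{2-[(4-methoxyphenyl)methoxy]ethyl}-2-methyloxiran-2-yl]propanoate | CCOC(=O)CC[C@]1(C)O[C@H]1CCOCc2ccc(OC)cc2 | intermediate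
10 | 3-[(2S,3S)-3-{2-[(4-methoxyphenyl)methoxy]ethyl}-2-methyloxiran-2-yl]propanoic acid | OC(=O)CC[C@]1(C)O[C@H]1CCOCc2ccc(OC)cc2 | intermediate (not isolated)
11 | (5R)-5-{(1S)-1-hydroxy-3-[(4-methoxyphenyl)methoxy]propyl}-5-methyloxolan-2-one | C[C@@]1(CCC(=O)O1)[C@@H](O)CCOCc2ccc(OC)cc2 | intermediate
12 | (4R,5S)-7-[(4-methoxyphenyl)methoxy]-4-methylheptane-1,4,5-triol | OCCC[C@@](C)(O)[C@@H](O)CCOCc1ccc(OC)cc1 | intermediate
13 | 1-methoxy-4-({[(3S,4R)-4-methyl-3,4,7-tris(triethylsilyloxy)heptyl]oxy}methyl)benzene | CC[Si](CC)(CC)OCCC[C@@](C)(O[Si](CC)(CC)CC)[C@@H](O[Si](CC)(CC)CC)CCOCc1ccc(OC)cc1 | intermediate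
14 | (4R,5S)-7-[(4-methoxyphenyl)methoxy]-4-methyl-4,5-bis(triethylsilyloxy)heptanal | O=CCC[C@@](C)(O[Si](CC)(CC)CC)[C@@H](O[Si](CC)(CC)CC)CCOCc1ccc(OC)cc1 | intermediate
15 | 3-bromopropan-1-ol | OCCCBr | starting material
16 | (3-bromopropoxy)(tert-butyl)diphenylsilane | BrCCCO[Si](c1ccccc1)(c1ccccc1)C(C)(C)C | intermediate
17 | ethyl 2-(diphenoxyphosphoryl)acetate | CCOC(=O)CP(=O)(Oc1ccccc1)Oc1ccccc1 | starting material
18 | rac-ethyl 5-[(tert-butyldiphenylsilyl)oxy]-2-(diphenoxyphosphoryl)pentanoate | CCOC(=O)C(CCCO[Si](c1ccccc1)(c1ccccc1)C(C)(C)C)P(=O)(Oc1ccccc1)Oc1ccccc1 | intermediate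
19 | ethyl (2Z,6R,7S)-2-{3-[(tert-butyldiphenylsilyl)oxy]propyl}-9-[(4-methoxyphenyl)methoxy]-6-methyl-6,7-bis(triethylsilyloxy)non-2-enoate | CCOC(=O)/C(CCCO[Si](c1ccccc1)(c1ccccc1)C(C)(C)C)=C\CC[C@@](C)(O[Si](CC)(CC)CC)[C@@H](O[Si](CC)(CC)CC)CCOCc1ccc(OC)cc1 | intermediate
20 | (2Z,6R,7S)-2-{3-[(tert-butyldiphenylsilyl)oxy]propyl}-9-[(4-methoxyphenyl)methoxy]-6-methyl-6,7-bis(triethylsilyloxy)non-2-en-1-ol | OC/C(CCCO[Si](c1ccccc1)(c1ccccc1)C(C)(C)C)=C\CC[C@@](C)(O[Si](CC)(CC)CC)[C@@H](O[Si](CC)(CC)CC)CCOCc1ccc(OC)cc1 | intermediate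
21 | [(2R,3S)-2-{3-[(tert-butyldiphenylsilyl)oxy]propyl}-3-{(3R,4S)-6-[(4-methoxyphenyl)methoxy]-3-methyl-3,4-bis(triethylsilyloxy)hexyl}oxiran-2-yl]methanol | OC[C@@]1(CCCO[Si](c2ccccc2)(c2ccccc2)C(C)(C)C)O[C@H]1CC[C@@](C)(O[Si](CC)(CC)CC)[C@@H](O[Si](CC)(CC)CC)CCOCc2ccc(OC)cc2 | intermediate
22 | (2S,3S)-2-{3-[(tert-butyldiphenylsilyl)oxy]propyl}-3-{(3R,4S)-6-[(4-methoxyphenyl)methoxy]-3-methyl-3,4-bis(triethylsilyloxy)hexyl}oxirane-2-carbaldehyde | O=C[C@@]1(CCCO[Si](c2ccccc2)(c2ccccc2)C(C)(C)C)O[C@H]1CC[C@@](C)(O[Si](CC)(CC)CC)[C@@H](O[Si](CC)(CC)CC)CCOCc2ccc(OC)cc2 | intermediate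
23 | tert-butyl(3-{(2R,3S)-2-ethenyl-3-[(3R,4S)-6-[(4-methoxyphenyl)methoxy]-3-methyl-3,4-bis(triethylsilyloxy)hexyl]oxiran-2-yl}propoxy)diphenylsilane | C=C[C@@]1(CCCO[Si](c2ccccc2)(c2ccccc2)C(C)(C)C)O[C@H]1CC[C@@](C)(O[Si](CC)(CC)CC)[C@@H](O[Si](CC)(CC)CC)CCOCc2ccc(OC)cc2 | intermediate
24 | (3S,4R)-6-[(2S,3R)-3-{3-[(tert-butyldiphenylsilyl)oxy]propyl}-3-ethenyloxiran-2-yl]-1-[(4-methoxyphenyl)methoxy]-4-methyl-4-(triethylsilyloxy)hexan-3-ol (key-step precursor) | C=C[C@@]1(CCCO[Si](c2ccccc2)(c2ccccc2)C(C)(C)C)O[C@H]1CC[C@@](C)(O[Si](CC)(CC)CC)[C@@H](O)CCOCc2ccc(OC)cc2 | intermediate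
25 | (2S,3S,6R,7S)-2-{3-[(tert-butyldiphenylsilyl)oxy]propyl}-2-ethenyl-7-{2-[(4-methoxyphenyl)methoxy]ethyl}-6-methyl-6-(triethylsilyloxy)oxepan-3-ol (key-step product) | C=C[C@]1(CCCO[Si](c2ccccc2)(c2ccccc2)C(C)(C)C)O[C@@H](CCOCc2ccc(OC)cc2)[C@](C)(O[Si](CC)(CC)CC)CC[C@@H]1O | intermediate
26 | (2S,3S,6R,7S)-3-[(tert-butyldimethylsilyl)oxy]-2-{3-[(tert-butyldiphenylsilyl)oxy]propyl}-2-ethenyl-7-{2-[(4-methoxyphenyl)methoxy]ethyl}-6-methyl-6-(triethylsilyloxy)oxepane | C=C[C@]1(CCCO[Si](c2ccccc2)(c2ccccc2)C(C)(C)C)O[C@@H](CCOCc2ccc(OC)cc2)[C@](C)(O[Si](CC)(CC)CC)CC[C@@H]1O[Si](C)(C)C(C)(C)C | intermediate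
27 | (2S,3R,6S,7S)-6-[(tert-butyldimethylsilyl)oxy]-7-ethenyl-7-(3-hydroxypropyl)-2-{2-[(4-methoxyphenyl)methoxy]ethyl}-3-methyloxepan-3-ol | C=C[C@]1(CCCO)O[C@@H](CCOCc2ccc(OC)cc2)[C@](C)(O)CC[C@@H]1O[Si](C)(C)C(C)(C)C | intermediate
28 | (2S,3R,6S,7S)-6-[(tert-butyldimethylsilyl)oxy]-7-ethenyl-7-(3-iodopropyl)-2-{2-[(4-methoxyphenyl)methoxy]ethyl}-3-methyloxepan-3-ol | C=C[C@]1(CCCI)O[C@@H](CCOCc2ccc(OC)cc2)[C@](C)(O)CC[C@@H]1O[Si](C)(C)C(C)(C)C | intermediate
29 | vicinal diol from 28 (1,2-dihydroxyethyl in place of ethenyl on C1; both carbinol epimers; ring stereocentres as in 28) | OCC(O)[C@]1(CCCI)O[C@@H](CCOCc2ccc(OC)cc2)[C@](C)(O)CC[C@@H]1O[Si](C)(C)C(C)(C)C | intermediate (not isolated)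
30 | (2R,3S,6R,7S)-3-[(tert-butyldimethylsilyl)oxy]-6-hydroxy-2-(3-iodopropyl)-7-{2-[(4-methoxyphenyl)methoxy]ethyl}-6-methyloxepane-2-carbaldehyde | O=C[C@]1(CCCI)O[C@@H](CCOCc2ccc(OC)cc2)[C@](C)(O)CC[C@@H]1O[Si](C)(C)C(C)(C)C | intermediate (not isolated)
31 | (1R,2S,5R,9S)-2-[(tert-butyldimethylsilyl)oxy]-1-(3-iodopropyl)-9-{2-[(4-methoxyphenyl)methoxy]ethyl}-5-methyl-6,8-dioxabicyclo[3.2.2]nonan-7-ol (both C7 epimers) | ICCC[C@@]12O[C@@H](CCOCc3ccc(OC)cc3)[C@@](C)(CC[C@@H]1O[Si](C)(C)C(C)(C)C)OC2O | intermediate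
32 | (1R,2S,5R,9S)-2-[(tert-butyldimethylsilyl)oxy]-1-(3-iodopropyl)-9-{2-[(4-methoxyphenyl)methoxy]ethyl}-5-methyl-6,8-dioxabicyclo[3.2.2]nonan-7-one | ICCC[C@@]12O[C@@H](CCOCc3ccc(OC)cc3)[C@@](C)(CC[C@@H]1O[Si](C)(C)C(C)(C)C)OC2=O | intermediate
33 | {3-[(1R,2S,5R,9S)-2-[(tert-butyldimethylsilyl)oxy]-9-{2-[(4-methoxyphenyl)methoxy]ethyl}-5-methyl-7-oxo-6,8-dioxabicyclo[3.2.2]nonan-1-yl]propyl}triphenylphosphonium iodide | [I-].C(CC[C@@]12O[C@@H](CCOCc3ccc(OC)cc3)[C@@](C)(CC[C@@H]1O[Si](C)(C)C(C)(C)C)OC2=O)[P+](c1ccccc1)(c1ccccc1)c1ccccc1 | intermediate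
34 | 1-[(tert-butyldimethylsilyl)oxy]propan-2-one | CC(=O)CO[Si](C)(C)C(C)(C)C | starting material
35 | triphenylphosphonium ylide of 33 (3-(triphenylphosphoranylidene)propyl on C1) | C(CC[C@@]12O[C@@H](CCOCc3ccc(OC)cc3)[C@@](C)(CC[C@@H]1O[Si](C)(C)C(C)(C)C)OC2=O)=P(c1ccccc1)(c1ccccc1)c1ccccc1 | intermediate (not isolated)
36 | (1R,2S,5R,9S)-2-[(tert-butyldimethylsilyl)oxy]-1-{(3Z)-5-[(tert-butyldimethylsilyl)oxy]-4-methylpent-3-en-1-yl}-9-{2-[(4-methoxyphenyl)methoxy]ethyl}-5-methyl-6,8-dioxabicyclo[3.2.2]nonan-7-one | C/C(=C/CC[C@@]12O[C@@H](CCOCc3ccc(OC)cc3)[C@@](C)(CC[C@@H]1O[Si](C)(C)C(C)(C)C)OC2=O)CO[Si](C)(C)C(C)(C)C | intermediate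
37 | (1R,2S,5R,9S)-2-[(tert-butyldimethylsilyl)oxy]-1-{(3Z)-5-[(tert-butyldimethylsilyl)oxy]-4-methylpent-3-en-1-yl}-9-(2-hydroxyethyl)-5-methyl-6,8-dioxabicyclo[3.2.2]nonan-7-one | C/C(=C/CC[C@@]12O[C@@H](CCO)[C@@](C)(CC[C@@H]1O[Si](C)(C)C(C)(C)C)OC2=O)CO[Si](C)(C)C(C)(C)C | intermediate
38 | (1R,2S,5R,9S)-2-[(tert-butyldimethylsilyl)oxy]-1-{(3Z)-5-[(tert-butyldimethylsilyl)oxy]-4-methylpent-3-en-1-yl}-9-(2-iodoethyl)-5-methyl-6,8-dioxabicyclo[3.2.2]nonan-7-one | C/C(=C/CC[C@@]12O[C@@H](CCI)[C@@](C)(CC[C@@H]1O[Si](C)(C)C(C)(C)C)OC2=O)CO[Si](C)(C)C(C)(C)C | intermediate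
39 | but-2-yn-1-ol | CC#CCO | starting material
40 | sodium 2,2-bis(2-methoxyethoxy)-3-methyl-2,5-dihydro-1,2-oxaluminol-2-uide (cyclic alkenylaluminate) | [Na+].COCCO[Al-]1(OCCOC)OCC=C1C | intermediate (not isolated)
41 | (2Z)-3-iodobut-2-en-1-ol | C/C(I)=C/CO | intermediate
42 | tert-butyl{[(2Z)-3-iodobut-2-en-1-yl]oxy}dimethylsilane | C/C(I)=C/CO[Si](C)(C)C(C)(C)C | intermediate
43 | alkylzinc iodide from 38 (2-(iodozincio)ethyl on C3) | C/C(=C/CC[C@@]12O[C@@H](CC[Zn]I)[C@@](C)(CC[C@@H]1O[Si](C)(C)C(C)(C)C)OC2=O)CO[Si](C)(C)C(C)(C)C | intermediate (not isolated)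
44 | (1R,2S,5R,9S)-2-[(tert-butyldimethylsilyl)oxy]-9-{(3Z)-5-[(tert-butyldimethylsilyl)oxy]-3-methylpent-3-en-1-yl}-1-{(3Z)-5-[(tert-butyldimethylsilyl)oxy]-4-methylpent-3-en-1-yl}-5-methyl-6,8-dioxabicyclo[3.2.2]nonan-7-one | C/C(=C/CC[C@@]12O[C@@H](CC/C(C)=C\CO[Si](C)(C)C(C)(C)C)[C@@](C)(CC[C@@H]1O[Si](C)(C)C(C)(C)C)OC2=O)CO[Si](C)(C)C(C)(C)C | intermediate
45 | (1R,2S,5R,9S)-2-hydroxy-9-[(3Z)-5-hydroxy-3-methylpent-3-en-1-yl]-1-[(3Z)-5-hydroxy-4-methylpent-3-en-1-yl]-5-methyl-6,8-dioxabicyclo[3.2.2]nonan-7-one (CNP0105745.1) | C/C(=C/CC[C@@]12O[C@@H](CC/C(C)=C\CO)[C@@](C)(CC[C@@H]1O)OC2=O)CO | target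

Total step count: 31. Longest linear sequence: 27 steps (steps 1–9, 12–27, 30 and 31); steps 10–11 and 28–29 are side branches.

Steps most likely to fail

Step 18 (key step). Ionisation at the tertiary allylic C1 may outrun the entropically slow seven-membered ring closure, so that elimination, a 1,2-shift or attack by a silyl ether oxygen takes over. The fallback activates the nucleophile instead of protonating the epoxide. From 24, heating with (Bu3Sn)2O in toluene with azeotropic removal of water should give the tributylstannyl ether F1. Zn(OTf)2 in toluene at 80 °C is then a known promoter for the 7-endo opening of vinyl epoxides by tin alkoxides and should give the stannyl ether of the oxepanol F2. Aqueous work-up cleaves the O–Sn bond and returns to the route at 25.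

Step 25. The ylide may be consumed by intramolecular acylation at the lactone carbonyl (a five-membered ring closure), or the Z/E control with the ketone may be poor. The fallback builds chain A by a Z-selective phosphonate olefination of an aldehyde and re-forms the lactone afterwards. From iodide 32, Kornblum-type oxidation with anhydrous Me3NO in DMSO should give the aldehyde F3. Still–Gennari olefination with ethyl 2-[bis(2,2,2-trifluoroethoxy)phosphoryl]propanoate (KN(SiMe3)2, 18-crown-6, THF, −78 °C) should give the (Z)-α-methyl enoate F4. i-Bu2AlH (CH2Cl2, −78 °C) reduces the ester to the allylic alcohol and the lactone to the lactol, giving the lactol allylic alcohol F5. t-BuMe2SiCl/imidazole silylates only the primary allylic hydroxyl, giving the lactol silyl ether F6. nPr4N[RuO4]/N-methylmorpholine N-oxide reoxidises the lactol and returns to the route at 36.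

Step 17. The rate difference between the secondary and the tertiary triethylsilyl ether may be too small, so that over-deprotection frees the C4 oxygen, which would then cyclise in the wrong sense. The fallback strips both silyl ethers and rebuilds the pattern by sterically controlled acylation. From 23, Bu4NF (2.2 equiv, THF, −20 °C; the primary TBDPS ether reacts more slowly) should give the diol F7. Ac2O/pyridine acylates only the secondary C3–OH, giving the C3 acetate F8. Et3SiOTf/2,6-lutidine (CH2Cl2, −78 °C) silylates the tertiary C4–OH, giving the acetate triethylsilyl ether F9. K2CO3/MeOH (0 °C) removes the acetate and returns to the route at 24.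

Further compounds
F1 | step 18 | tributylstannyl ether of 24 at the C3 oxygen | C=C[C@@]1(CCCO[Si](c2ccccc2)(c2ccccc2)C(C)(C)C)O[C@H]1CC[C@@](C)(O[Si](CC)(CC)CC)[C@@H](O[Sn](CCCC)(CCCC)CCCC)CCOCc2ccc(OC)cc2
F2 | step 18 | tributylstannyl ether of 25 at the ring carbinol (C7) oxygen | C=C[C@]1(CCCO[Si](c2ccccc2)(c2ccccc2)C(C)(C)C)O[C@@H](CCOCc2ccc(OC)cc2)[C@](C)(O[Si](CC)(CC)CC)CC[C@@H]1O[Sn](CCCC)(CCCC)CCCC
F3 | step 25 | 3-[(1R,2S,5R,9S)-2-[(tert-butyldimethylsilyl)oxy]-9-{2-[(4-methoxyphenyl)methoxy]ethyl}-5-methyl-7-oxo-6,8-dioxabicyclo[3.2.2]nonan-1-yl]propanal | O=CCC[C@@]12O[C@@H](CCOCc3ccc(OC)cc3)[C@@](C)(CC[C@@H]1O[Si](C)(C)C(C)(C)C)OC2=O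
F4 | step 25 | ethyl (2Z)-5-[(1R,2S,5R,9S)-2-[(tert-butyldimethylsilyl)oxy]-9-{2-[(4-methoxyphenyl)methoxy]ethyl}-5-methyl-7-oxo-6,8-dioxabicyclo[3.2.2]nonan-1-yl]-2-methylpent-2-enoate | CCOC(=O)/C(C)=C\CC[C@@]12O[C@@H](CCOCc3ccc(OC)cc3)[C@@](C)(CC[C@@H]1O[Si](C)(C)C(C)(C)C)OC2=O
F5 | step 25 | (1R,2S,5R,9S)-2-[(tert-butyldimethylsilyl)oxy]-1-[(3Z)-5-hydroxy-4-methylpent-3-en-1-yl]-9-{2-[(4-methoxyphenyl)methoxy]ethyl}-5-methyl-6,8-dioxabicyclo[3.2.2]nonan-7-ol (both C7 epimers) | C/C(=C/CC[C@@]12O[C@@H](CCOCc3ccc(OC)cc3)[C@@](C)(CC[C@@H]1O[Si](C)(C)C(C)(C)C)OC2O)CO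
F6 | step 25 | (1R,2S,5R,9S)-2-[(tert-butyldimethylsilyl)oxy]-1-{(3Z)-5-[(tert-butyldimethylsilyl)oxy]-4-methylpent-3-en-1-yl}-9-{2-[(4-methoxyphenyl)methoxy]ethyl}-5-methyl-6,8-dioxabicyclo[3.2.2]nonan-7-ol (both C7 epimers) | C/C(=C/CC[C@@]12O[C@@H](CCOCc3ccc(OC)cc3)[C@@](C)(CC[C@@H]1O[Si](C)(C)C(C)(C)C)OC2O)CO[Si](C)(C)C(C)(C)C
F7 | step 17 | (3S,4R)-6-[(2S,3R)-3-{3-[(tert-butyldiphenylsilyl)oxy]propyl}-3-ethenyloxiran-2-yl]-1-[(4-methoxyphenyl)methoxy]-4-methylhexane-3,4-diol | C=C[C@@]1(CCCO[Si](c2ccccc2)(c2ccccc2)C(C)(C)C)O[C@H]1CC[C@@](C)(O)[C@@H](O)CCOCc2ccc(OC)cc2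
F8 | step 17 | 3-O-acetate of F7 | C=C[C@@]1(CCCO[Si](c2ccccc2)(c2ccccc2)C(C)(C)C)O[C@H]1CC[C@@](C)(O)[C@@H](OC(C)=O)CCOCc2ccc(OC)cc2
F9 | step 17 | 3-O-acetate 4-O-triethylsilyl ether of F7 | C=C[C@@]1(CCCO[Si](c2ccccc2)(c2ccccc2)C(C)(C)C)O[C@H]1CC[C@@](C)(O[Si](CC)(CC)CC)[C@@H](OC(C)=O)CCOCc2ccc(OC)cc2
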